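**Plan**
1. Retrosynthesis: remove the tiglate (O8) and the acetate, cut C13–C11 (Stille), then C11–C7 and O6–C12 of the butenolide (glyoxylate aldol at C7, lactonization onto O6), which leaves a ten-membered ring at the 1,6-dione level.
2. Cut C8–C9 and reconnect C1–C6 (retro anionic oxy-Cope). The feature that allows this: the ring oxygens on C1 (ketone) and C6 (lactone O) lie 1,6 across the ten-membered ring, and the arc C1–C6 carries the 4,5-oxirane as a cis epoxide. That is exactly a cyclohexane-1,2-diol with one vinyl arm on each carbinol carbon (C10=C9 on C1, C7=C8 on C6).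
3. Forward: the six-membered ring first (3-methylcyclohexenone → epoxy ketone → C1 quaternary methyl ether → alkoxyvinyl addition at C6), then ring expansion 6 → 10 with enolate trapping at C7, then the butenolide ring, then the two esters.
4. Stereochemistry: C4/C5 come from a catalyst-controlled epoxidation; C1 and C6 of the cyclohexane are set relative to the epoxide and relayed to C8 through a chair transition state; C6 is re-created by chelation-controlled reduction and C10 by protonation of the C1 enol ether.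

Key step: step 9

Remark: germacrane locants are used throughout (ring C1–C10, C11–C13 on C7, C14 on C10, C15 on C4). The catalyst pseudoenantiomer in step 1 is assumed to be the one that gives the (1R,6R)-epoxide, and (10R) is assumed to be the more stable C10 epimer of the 1-ketone.

Step 1
Reactants: 1 3-methylcyclohex-2-en-1-one
Product: 2 (1R,6R)-6-methyl-7-oxabicyclo[4.1.0]heptan-2-one
Conditions: 9-amino-9-deoxy-epi-quinidine (10 mol %), CF3CO2H (20 mol %), 50% aq. H2O2, 1,4-dioxane, 35 °C
Reagents that add atoms: hydrogen peroxide, OO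
Why: Iminium-activated nucleophilic (Weitz–Scheffer-type) epoxidation of a cyclic enone with a chiral primary amine salt, in which the catalyst selects the enone face and so fixes C4 and C5 together as the cis oxirane.

Step 2
Reactants: 2 (1R,6R)-6-methyl-7-oxabicyclo[4.1.0]heptan-2-one
Product: 3 (1R,6R)-3-(2-hydroxypropan-2-yl)-6-methyl-7-oxabicyclo[4.1.0]heptan-2-one (C3 epimers)
Conditions: LiN(iPr)2, THF, −78 °C; acetone; aq. NH4Cl
Reagents that add atoms: acetone, CC(C)=O
Why: Kinetic deprotonation can occur only at C1 (the other alpha carbon is the oxirane CH), and aldol addition to acetone brings in C9, C10 and C14; the new centre is removed again in step 3.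

Step 3
Reactants: 3 (1R,6R)-3-(2-hydroxypropan-2-yl)-6-methyl-7-oxabicyclo[4.1.0]heptan-2-one
Product: 5 (1R,6R)-6-methyl-3-(propan-2-ylidene)-7-oxabicyclo[4.1.0]heptan-2-one, via mesylate 4 (not isolated)
Conditions: MsCl, Et3N, CH2Cl2, 0 °C; then DBU, 25 °C
Reagents that add atoms: none
Why: Sulfonylation and E1cB elimination complete the aldol condensation to the conjugated enone; any isopropenyl regioisomer is harmless because it should give the same dienolate in step 4.

Step 4
Reactants: 5 (1R,6R)-6-methyl-3-(propan-2-ylidene)-7-oxabicyclo[4.1.0]heptan-2-one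
Product: 6 (1R,3S,6R)-3-hydroxy-6-methyl-3-(prop-1-en-2-yl)-7-oxabicyclo[4.1.0]heptan-2-one
Conditions: KN(SiMe3)2, THF, −78 °C; 3-phenyl-2-(phenylsulfonyl)oxaziridine, −78 °C; aq. NH4Cl
Reagents that add atoms: 3-phenyl-2-(phenylsulfonyl)oxaziridine, O=S(=O)(c1ccccc1)N1OC1c1ccccc1
Why: Gamma-deprotonation gives the cross-conjugated dienolate, which should take up electrophilic oxygen at the alpha carbon C1 (deconjugative enolate hydroxylation with an N-sulfonyloxaziridine) on the face away from the oxirane oxygen, so that the C1 hydroxyl is set trans to the epoxide oxygen.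

Step 5
Reactants: 6 (1R,3S,6R)-3-hydroxy-6-methyl-3-(prop-1-en-2-yl)-7-oxabicyclo[4.1.0]heptan-2-one
Product: 7 (1R,3S,6R)-3-methoxy-6-methyl-3-(prop-1-en-2-yl)-7-oxabicyclo[4.1.0]heptan-2-one
Conditions: NaH, MeI, THF–DMF, 0 °C
Reagents that add atoms: iodomethane, CI
Why: Williamson etherification of the tertiary alkoxide of a ketone that has no enolizable alpha hydrogen; the methyl ether later serves as chelating group (step 8) and as the mask of the C1 carbonyl (step 9).

Step 6
Reactants: 8 (4-methoxyphenyl)methanol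
Product: 11 1-[(ethynyloxy)methyl]-4-methoxybenzene, via dichlorovinyl ether 9 (not isolated), via lithium acetylide 10 (not isolated)
Conditions: KH, THF, 0 °C; Cl2C=CHCl, −50 → 25 °C; then n-BuLi (2.4 equiv), −78 → −40 °C; MeOH, −78 °C
Reagents that add atoms: trichloroethene, ClC=C(Cl)Cl
Why: Alkoxide addition–elimination on trichloroethene gives the 1,2-dichlorovinyl ether, and dehydrochlorination followed by lithium–chlorine exchange gives the metalated ynol ether that is protonated on quench (standard ynol ether synthesis from an alcohol); the product is kept cold because benzylic ynol ethers rearrange on heating.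

Step 7
Reactants: 11 1-[(ethynyloxy)methyl]-4-methoxybenzene
Product: 12 tributyl{(Z)-2-[(4-methoxyphenyl)methoxy]ethenyl}stannane
Conditions: Bu3SnH, Et3B (cat.), air, toluene, −20 → 20 °C
Reagents that add atoms: tributylstannane, CCCC[SnH](CCCC)CCCC
Why: Radical hydrostannation of an alkoxyalkyne places tin on the beta carbon and is anti-selective under kinetic, low-temperature initiation, which should give the (Z)-beta-stannyl enol ether.

Step 8
Reactants: 7 (1R,3S,6R)-3-methoxy-6-methyl-3-(prop-1-en-2-yl)-7-oxabicyclo[4.1.0]heptan-2-one; 12 tributyl{(Z)-2-[(4-methoxyphenyl)methoxy]ethenyl}stannane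
Product: 14 (1S,2R,3S,6R)-3-methoxy-2-{(Z)-2-[(4-methoxyphenyl)methoxy]ethenyl}-6-methyl-3-(prop-1-en-2-yl)-7-oxabicyclo[4.1.0]heptan-2-ol, via vinyllithium 13 (not isolated)
Conditions: 12, n-BuLi, THF, −78 °C; then 7, −78 → −40 °C; aq. NH4Cl
Reagents that add atoms: none
Why: Tin–lithium exchange gives the configurationally stable cis-2-alkoxyvinyllithium with retention, and its chelation-controlled 1,2-addition to the non-enolizable ketone (lithium bridging C6=O and the C1 methoxy group) should occur anti to the oxirane oxygen and anti to the isopropenyl group, which sets the C6 hydroxyl cis to the epoxide oxygen and trans to the methoxy group.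

Step 9
Reactants: 14 (1S,2R,3S,6R)-3-methoxy-2-{(Z)-2-[(4-methoxyphenyl)methoxy]ethenyl}-6-methyl-3-(prop-1-en-2-yl)-7-oxabicyclo[4.1.0]heptan-2-ol
Product: 17 ethyl 2-hydroxy-2-[(1R,4S,6Z,10R)-7-methoxy-4-[(4-methoxyphenyl)methoxy]-6,10-dimethyl-2-oxo-11-oxabicyclo[8.1.0]undec-6-en-3-yl]acetate (epimers at C7 and C11), via potassium alkoxide 15 (not isolated), via potassium enolate 16 (not isolated)
Conditions: KN(SiMe3)2, 18-crown-6, THF, −78 → −20 °C; then ethyl glyoxylate (freshly depolymerized), −78 °C; AcOH, −78 °C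
Reagents that add atoms: ethyl glyoxylate, CCOC(=O)C=O
Why: Deprotonation gives alkoxide 15, in which the C1–C6 bond lies between the two vinyl units and is flanked by the C6 oxido and C1 methoxy groups, so a [3,3]-sigmatropic shift (anionic oxy-Cope rearrangement, the reaction type that turns 1,2-divinylcyclohexanols into cyclodec-5-enones) breaks C1–C6 and forms C8–C9. The ten-membered carbocycle is therefore closed by a four-atom ring expansion of the cyclohexane through a six-membered chair transition state, not by an end-to-end cyclization, and the cis-4,5-epoxide is carried over unchanged from the six-membered ring. C8 is the only new stereocentre: with the two vinyl groups trans-diequatorial only one chair is available, the (Z)-enol ether places the C8 alkoxy group axial and syn to the C6 oxido group (where K+ can bridge both oxygens), and the (6R) carbinol centre is thereby relayed to (8S). The rearrangement has to outrun beta-elimination of the C8 alkoxide from enolate 16 and a dissociative retro-allylation course; the doubly donor-substituted breaking bond and the crown-ether-separated potassium alkoxide should let it proceed below −20 °C, and because the C1 oxygen emerges as a methyl enol ether only the C6 enolate is nucleophilic. Enolate 16 is then trapped at C7 by ethyl glyoxylate (aldol addition); the C7 and C11 configurations do not matter because both centres become sp2 in step 11.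

Step 10
Reactants: 17 ethyl 2-hydroxy-2-[(1R,4S,6Z,10R)-7-methoxy-4-[(4-methoxyphenyl)methoxy]-6,10-dimethyl-2-oxo-11-oxabicyclo[8.1.0]undec-6-en-3-yl]acetate
Product: 19 (4R,5S,6S,8S,10R)-4,5-epoxy-11-hydroxy-8-[(4-methoxybenzyl)oxy]-1-oxo-13-norgermacran-12,6-olide (epimers at C7 and C11), via diol ester 18 (not isolated)
Conditions: Zn(BH4)2, Et2O, −30 °C; aq. NH4Cl; then pyridinium p-toluenesulfonate, THF–H2O, 40 °C
Reagents that add atoms: water, O
Why: Chelation-controlled reduction of the alpha,beta-epoxy ketone should set C6, since the five-membered zinc chelate through the oxirane oxygen (anti epoxy alcohol) and the six-membered chelate through the C8 ether oxygen (1,3-syn) call for the same face; mild acid then closes the gamma-lactone and hydrolyses the C1 methyl enol ether, C10 being set by protonation and settling through enolization at the more stable epimer.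

Step 11
Reactants: 19 (4R,5S,6S,8S,10R)-4,5-epoxy-11-hydroxy-8-[(4-methoxybenzyl)oxy]-1-oxo-13-norgermacran-12,6-olide
Product: 20 (4R,5S,6S,8S,10R)-4,5-epoxy-11-hydroxy-8-[(4-methoxybenzyl)oxy]-1-oxo-13-norgermacr-7(11)-en-12,6-olide (enol form of the alpha-keto lactone)
Conditions: Dess–Martin periodinane, NaHCO3, CH2Cl2, 0 → 25 °C
Reagents that add atoms: none
Why: Dess–Martin oxidation of the secondary alpha-hydroxy lactone gives an alpha-keto lactone that should exist as its enol toward C7 (the only alpha hydrogen), so the C7=C11 double bond is placed unambiguously and the C7/C11 epimer mixture converges.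

Step 12
Reactants: 20 (4R,5S,6S,8S,10R)-4,5-epoxy-11-hydroxy-8-[(4-methoxybenzyl)oxy]-1-oxo-13-norgermacr-7(11)-en-12,6-olide
Product: 21 (4R,5S,6S,8S,10R)-4,5-epoxy-8-[(4-methoxybenzyl)oxy]-1-oxo-11-[(trifluoromethanesulfonyl)oxy]-13-norgermacr-7(11)-en-12,6-olide
Conditions: PhNTf2, Et3N, DMAP (cat.), CH2Cl2, 0 °C
Reagents that add atoms: N-phenylbis(trifluoromethanesulfonimide), O=S(=O)(N(c1ccccc1)S(=O)(=O)C(F)(F)F)C(F)(F)F
Why: O-sulfonylation of the acidic enol (enol triflate formation) under conditions too weakly basic to touch the C1 ketone or the gamma hydrogen at C6.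

Step 13
Reactants: 21 (4R,5S,6S,8S,10R)-4,5-epoxy-8-[(4-methoxybenzyl)oxy]-1-oxo-11-[(trifluoromethanesulfonyl)oxy]-13-norgermacr-7(11)-en-12,6-olide
Product: 22 (4R,5S,6S,8S,10R)-4,5-epoxy-13-hydroxy-8-[(4-methoxybenzyl)oxy]-1-oxogermacr-7(11)-en-12,6-olide
Conditions: Bu3SnCH2OH, Pd(PPh3)4 (5 mol %), LiCl, 1,4-dioxane, 90 °C
Reagents that add atoms: (tributylstannyl)methanol, CCCC[Sn](CO)(CCCC)CCCC
Why: Stille coupling of an alkenyl triflate with a hydroxymethylstannane installs C13 on C11 without touching any stereocentre; the alcohol is acetylated only afterwards so that no allylic acetate meets zerovalent palladium.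

Step 14
Reactants: 22 (4R,5S,6S,8S,10R)-4,5-epoxy-13-hydroxy-8-[(4-methoxybenzyl)oxy]-1-oxogermacr-7(11)-en-12,6-olide
Product: 23 (4R,5S,6S,8S,10R)-13-acetoxy-4,5-epoxy-8-[(4-methoxybenzyl)oxy]-1-oxogermacr-7(11)-en-12,6-olide
Conditions: Ac2O, pyridine, DMAP (cat.), CH2Cl2, 0 °C
Reagents that add atoms: acetic anhydride, CC(=O)OC(C)=O
Why: DMAP-catalysed acetylation of the only free hydroxyl group.

Step 15
Reactants: 23 (4R,5S,6S,8S,10R)-13-acetoxy-4,5-epoxy-8-[(4-methoxybenzyl)oxy]-1-oxogermacr-7(11)-en-12,6-olide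
Product: 24 (4R,5S,6S,8S,10R)-13-acetoxy-4,5-epoxy-8-hydroxy-1-oxogermacr-7(11)-en-12,6-olide
Conditions: DDQ, CH2Cl2–pH 7 buffer, 0 → 25 °C
Reagents that add atoms: none
Why: Oxidative cleavage of the 4-methoxybenzyl ether under neutral conditions that should spare the epoxide, the acetate and the base-sensitive butenolide.

Step 16
Reactants: 24 (4R,5S,6S,8S,10R)-13-acetoxy-4,5-epoxy-8-hydroxy-1-oxogermacr-7(11)-en-12,6-olide
Product: 25 CNP0229937.1, (4R,5S,6S,8S,10R)-13-acetoxy-4,5-epoxy-1-oxo-8-[(E)-2-methylbut-2-enoyloxy]germacr-7(11)-en-12,6-olide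
Conditions: (E)-2-methylbut-2-enoyl chloride, pyridine, DMAP, CH2Cl2, 0 → 25 °C
Reagents that add atoms: (E)-2-methylbut-2-enoyl chloride, C/C=C(\C)C(Cl)=O
Why: DMAP-catalysed acylation of the secondary C8 alcohol with the thermodynamically stable (E)-acid chloride, carried out promptly and under weakly basic conditions to forestall lactone migration to O8 and deprotonation at C6.

**Compound list**
1 | 3-methylcyclohex-2-en-1-one | CC1=CC(=O)CCC1 | starting material
2 | (1R,6R)-6-methyl-7-oxabicyclo[4.1.0]heptan-2-one | O=C1CCC[C@@]2(C)O[C@@H]12 | intermediate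
3 | (1R,6R)-3-(2-hydroxypropan-2-yl)-6-methyl-7-oxabicyclo[4.1.0]heptan-2-one (C3 epimers) | O=C1C(C(C)(C)O)CC[C@@]2(C)O[C@@H]12 | intermediate
4 | mesylate of 3, not isolated | O=C1C(C(C)(C)OS(C)(=O)=O)CC[C@@]2(C)O[C@@H]12 | intermediate
5 | (1R,6R)-6-methyl-3-(propan-2-ylidene)-7-oxabicyclo[4.1.0]heptan-2-one | O=C1C(=C(C)C)CC[C@@]2(C)O[C@@H]12 | intermediate
6 | (1R,3S,6R)-3-hydroxy-6-methyl-3-(prop-1-en-2-yl)-7-oxabicyclo[4.1.0]heptan-2-one | O=C1[C@@](O)(C(C)=C)CC[C@@]2(C)O[C@@H]12 | intermediate
7 | (1R,3S,6R)-3-methoxy-6-methyl-3-(prop-1-en-2-yl)-7-oxabicyclo[4.1.0]heptan-2-one | O=C1[C@@](OC)(C(C)=C)CC[C@@]2(C)O[C@@H]12 | intermediate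
8 | (4-methoxyphenyl)methanol | COc1ccc(CO)cc1 | starting material
9 | 1-{[(1,2-dichloroethenyl)oxy]methyl}-4-methoxybenzene, not isolated | COc1ccc(COC(Cl)=CCl)cc1 | intermediate
10 | lithium [(4-methoxyphenyl)methoxy]acetylide, not isolated | [Li]C#COCc1ccc(OC)cc1 | intermediate
11 | 1-[(ethynyloxy)methyl]-4-methoxybenzene | C#COCc1ccc(OC)cc1 | intermediate
12 | tributyl{(Z)-2-[(4-methoxyphenyl)methoxy]ethenyl}stannane | CCCC[Sn](CCCC)(CCCC)/C=C\OCc1ccc(OC)cc1 | intermediate
13 | {(Z)-2-[(4-methoxyphenyl)methoxy]ethenyl}lithium, not isolated | [Li]/C=C\OCc1ccc(OC)cc1 | intermediate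
14 | (1S,2R,3S,6R)-3-methoxy-2-{(Z)-2-[(4-methoxyphenyl)methoxy]ethenyl}-6-methyl-3-(prop-1-en-2-yl)-7-oxabicyclo[4.1.0]heptan-2-ol | O[C@@]1(/C=C\OCc2ccc(OC)cc2)[C@@](OC)(C(C)=C)CC[C@@]3(C)O[C@@H]13 | intermediate
15 | potassium alkoxide of 14, not isolated | [K+].[O-][C@@]1(/C=C\OCc2ccc(OC)cc2)[C@@](OC)(C(C)=C)CC[C@@]3(C)O[C@@H]13 | intermediate
16 | potassium (1S,2Z,4S,6Z,10R)-7-methoxy-4-[(4-methoxyphenyl)methoxy]-6,10-dimethyl-11-oxabicyclo[8.1.0]undeca-2,6-dien-2-olate, not isolated | [K+].CO/C1=C(/C)C[C@H](OCc2ccc(OC)cc2)/C=C(\[O-])[C@@H]2O[C@]2(C)CC1 | intermediate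
17 | ethyl 2-hydroxy-2-[(1R,4S,6Z,10R)-7-methoxy-4-[(4-methoxyphenyl)methoxy]-6,10-dimethyl-2-oxo-11-oxabicyclo[8.1.0]undec-6-en-3-yl]acetate (epimers at C7 and C11) | CO/C1=C(/C)C[C@H](OCc2ccc(OC)cc2)C(C(O)C(=O)OCC)C(=O)[C@@H]2O[C@]2(C)CC1 | intermediate
18 | ethyl 2-hydroxy-2-[(1S,2S,4S,6Z,10R)-2-hydroxy-7-methoxy-4-[(4-methoxyphenyl)methoxy]-6,10-dimethyl-11-oxabicyclo[8.1.0]undec-6-en-3-yl]acetate, not isolated | CO/C1=C(/C)C[C@H](OCc2ccc(OC)cc2)C(C(O)C(=O)OCC)[C@H](O)[C@@H]2O[C@]2(C)CC1 | intermediate
19 | (4R,5S,6S,8S,10R)-4,5-epoxy-11-hydroxy-8-[(4-methoxybenzyl)oxy]-1-oxo-13-norgermacran-12,6-olide (epimers at C7 and C11) | COc1ccc(CO[C@H]2C[C@@H](C)C(=O)CC[C@@]3(C)O[C@H]3[C@H]3OC(=O)C(O)C23)cc1 | intermediate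
20 | (4R,5S,6S,8S,10R)-4,5-epoxy-11-hydroxy-8-[(4-methoxybenzyl)oxy]-1-oxo-13-norgermacr-7(11)-en-12,6-olide | COc1ccc(CO[C@H]2C[C@@H](C)C(=O)CC[C@@]3(C)O[C@H]3[C@H]3OC(=O)C(O)=C23)cc1 | intermediate
21 | (4R,5S,6S,8S,10R)-4,5-epoxy-8-[(4-methoxybenzyl)oxy]-1-oxo-11-[(trifluoromethanesulfonyl)oxy]-13-norgermacr-7(11)-en-12,6-olide | COc1ccc(CO[C@H]2C[C@@H](C)C(=O)CC[C@@]3(C)O[C@H]3[C@H]3OC(=O)C(OS(=O)(=O)C(F)(F)F)=C23)cc1 | intermediate
22 | (4R,5S,6S,8S,10R)-4,5-epoxy-13-hydroxy-8-[(4-methoxybenzyl)oxy]-1-oxogermacr-7(11)-en-12,6-olide | COc1ccc(CO[C@H]2C[C@@H](C)C(=O)CC[C@@]3(C)O[C@H]3[C@H]3OC(=O)C(CO)=C23)cc1 | intermediate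
23 | (4R,5S,6S,8S,10R)-13-acetoxy-4,5-epoxy-8-[(4-methoxybenzyl)oxy]-1-oxogermacr-7(11)-en-12,6-olide | COc1ccc(CO[C@H]2C[C@@H](C)C(=O)CC[C@@]3(C)O[C@H]3[C@H]3OC(=O)C(COC(C)=O)=C23)cc1 | intermediate
24 | (4R,5S,6S,8S,10R)-13-acetoxy-4,5-epoxy-8-hydroxy-1-oxogermacr-7(11)-en-12,6-olide | O[C@H]1C[C@@H](C)C(=O)CC[C@@]2(C)O[C@H]2[C@H]2OC(=O)C(COC(C)=O)=C12 | intermediate
25 | CNP0229937.1, (4R,5S,6S,8S,10R)-13-acetoxy-4,5-epoxy-1-oxo-8-[(E)-2-methylbut-2-enoyloxy]germacr-7(11)-en-12,6-olide | C/C=C(\C)C(=O)O[C@H]1C[C@@H](C)C(=O)CC[C@@]2(C)O[C@H]2[C@H]2OC(=O)C(COC(C)=O)=C12 | target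

**Count and risks**
Total step count: 16. Longest linear sequence: 14 (steps 1–5 and 8–16); steps 6 and 7 form the side branch to stannane 12.

Steps most likely to fail, most risky first:

Step 9. The potassium enolate 16 may expel the C8 alkoxide by beta-elimination before it is trapped, or the alkoxide may react by a dissociative retro-allylation and re-addition that bypasses the chair and erodes the transfer of chirality to C8. Fallback (charge-free rearrangement, setting out from 14): 14 would be silylated with N-(trimethylsilyl)imidazole in CH2Cl2 to the trimethylsilyl ether of 14 F1. F1 would be heated in toluene at 150 °C (sealed tube, N,O-bis(trimethylsilyl)acetamide as acid scavenger) so that the neutral siloxy-Cope rearrangement gives the ring-expanded C6 trimethylsilyl enol ether with the C1 methyl enol ether intact F2. A Mukaiyama aldol addition of F2 to ethyl glyoxylate (MgBr2·OEt2, CH2Cl2, −78 °C, aqueous work-up) would then give 17, where the route is rejoined.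

Step 10. Hydride delivery to C6 may show poor facial selectivity, because the C7 epimers and the competing chelates (oxirane oxygen, C8 ether oxygen, C11 hydroxyl) need not all favour one face in the ten-membered ring. Fallback (reagent control instead of substrate chelation, setting out from 17): a Corey–Bakshi–Shibata reduction of 17 with the oxazaborolidine enantiomer matched to the 6S face and catecholborane in toluene at −78 °C, followed by the same pyridinium p-toluenesulfonate treatment, would return to 19; this fallback makes no new compound F0.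

Step 4. Oxygen transfer to the dienolate may occur on the wrong face of C1, or with poor facial selectivity, since the oxirane is two atoms away. Fallback (reversed order of introducing the two C1 substituents, setting out from 2): 2 would be hydroxylated at C1 (LiN(iPr)2, then 3-phenyl-2-(phenylsulfonyl)oxaziridine) to (1R,6R)-3-hydroxy-6-methyl-7-oxabicyclo[4.1.0]heptan-2-one F3 and methylated (MeI, Ag2O) to (1R,6R)-3-methoxy-6-methyl-7-oxabicyclo[4.1.0]heptan-2-one F4. Enolization of F4 (LiN(iPr)2, −78 °C) and aldol addition to acetone would give (1R,3S,6R)-3-(2-hydroxypropan-2-yl)-3-methoxy-6-methyl-7-oxabicyclo[4.1.0]heptan-2-one F5, the carbon electrophile now taking the face that the oxygen electrophile preferred. Burgess dehydration of F5, which can only remove a methyl hydrogen, would give 7, where the route is rejoined.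

**Further compounds**
F1 | step 9 | trimethylsilyl ether of 14 | C[Si](C)(C)O[C@@]1(/C=C\OCc2ccc(OC)cc2)[C@@](OC)(C(C)=C)CC[C@@]3(C)O[C@@H]13
F2 | step 9 | ring-expanded C6 trimethylsilyl enol ether with C1 methyl enol ether | CO/C1=C(/C)C[C@H](OCc2ccc(OC)cc2)/C=C(\O[Si](C)(C)C)[C@@H]2O[C@]2(C)CC1
F0 | step 10 | none | none
F3 | step 4 | (1R,6R)-3-hydroxy-6-methyl-7-oxabicyclo[4.1.0]heptan-2-one (C3 epimers) | O=C1C(O)CC[C@@]2(C)O[C@@H]12
F4 | step 4 | (1R,6R)-3-methoxy-6-methyl-7-oxabicyclo[4.1.0]heptan-2-one (C3 epimers) | O=C1C(OC)CC[C@@]2(C)O[C@@H]12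
F5 | step 4 | (1R,3S,6R)-3-(2-hydroxypropan-2-yl)-3-methoxy-6-methyl-7-oxabicyclo[4.1.0]heptan-2-one | O=C1[C@@](OC)(C(C)(C)O)CC[C@@]2(C)O[C@@H]12
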